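Time comes first: each set-up has 40 min, and I ask what fraction of the substrate is left to be shared out over it.

| flask | substrate | free catalyst | time | remark |
|---|---|---|---|---|
| summer | 0.20 M (fed, over 32.0 min) | 0.78 mM | 40 min | all but substrate at the start; substrate goes in evenly over 32.0 min, the run ends at 40 min |
| noon | 0.20 M | 0.78 mM |  | one stirred flow tank at steady state, fed with the mixture as stated, mean residence time 40 min |
| midnight | 0.20 M | 0.78 mM | 40 min | everything together in a closed stirred flask, run for 40 min |

- the set-up with the highest amount of target at the outlet or at the end, in percent of the substrate put in ("none" if the first two lie within 2 percentage points) (summer / noon / midnight / none)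
- amount of target at the outlet or at the end, in percent of the substrate put in, summer
- amount of target at the outlet or at the end, in percent of the substrate put in, noon
- amount of target at the outlet or at the end, in percent of the substrate put in, midnight

- a species is counted by the substrate in it: one self-condensation product counts as two
- for a step with 2 of a species take k times the square, and two of it per event
- the stated concentrations are those of everything mixed, before any reaction; amounts are the same in each set-up
- the feed brings no volume worth counting
- run time (summer): 40 min

    2 substrate → self-condensation product (k1 = 0.0074 L mol⁻¹ s⁻¹)
    substrate + free catalyst ⇌ catalyst intermediate A (K2 = 8.1 L mol⁻¹, k2 = 2.2 L mol⁻¹ s⁻¹)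
    substrate ⇌ dormant form (K3 = 1.1, k3 = 0.0044 s⁻¹)
    catalyst intermediate A ⇌ catalyst intermediate B (K4 = 0.83, k4 = 0.37 s⁻¹)
    catalyst intermediate B ⇌ free catalyst + target (K5 = 1.7 M, k5 = 0.70 s⁻¹)

1. I count the pool, substrate plus dormant form, as a fraction w of the charge. Their exchange relaxes with a half-life of 1.38 min, much shorter than the run, so I hold free substrate at 47.6% of the pool.

2. Catalyst intermediate B goes on to target with probability 61.1%, so catalyst intermediate A ends as target with probability 45.4%. With free substrate at its opening level of 0.0952 M, I reckon free catalyst at 64.2% of its charge, and I keep that share throughout.

3. The catalyst then uses the pool at a·w, where a is a pseudo-first-order constant of 0.0143 min⁻¹. Self-condensation uses it at b·w², where b is 0.0403 min⁻¹.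

4. The two rates are equal at the crossover fraction x = a/b, the fraction left at which catalyst and self-condensation consume the pool equally, here 35.5%. Above x, self-condensation takes more in my reckoning.

5. The bench rule says to feed slowly and keep w low. A tank balance gives 43.9% left, so noon yields 25.1%. I roughly treat summer as the same tank: 25.1%.

6. The rule meets its border in the ratio a·t, which is 0.572, less than one. The catalyst is short of time, and a low w slows target as well.

7. For midnight, the closed flask, summing a·w over the falling fraction left gives 28.4%, ahead of my tank by 3.3 percentage points.

The forecast differs from my reckoning, which puts midnight first: it names none, with 27.3%, 27% and 28.5% for summer, noon and midnight, on the ground that “all three vessels end up at a similar yield”.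

The simulation gives 26.6%, 27.0% and 28.2% for summer, noon and midnight, so the choice is none.

At 40.0 min, the midnight pool reads 24.2%, below x, while the summer pool reads 43.8%, above it. A neighbour of summer, whose target lands under the 25% low end of the forecast's summer range, holds 4.7 × 10⁻⁴ M of free catalyst. Keeping my free share, a becomes 0.00862 min⁻¹ and x falls to 21.4%. The tank balance then leaves 47.4% and yields 16.3%. That neighbour gives 17.4% of target.

Its constants are those of an exercise; the flask was simulated.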